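**Retrosynthetic overview** (isochromene numbering: O2, C1, C3, C4, C4a, C5–C8, C8a)
1. Target 27 ⇐ silyl ether 26 ⇐ des-chloro bicycle 25 (late C5 chlorination) ⇐ monocyclic dihydrofuranyl diynone 23, by one gold-catalysed operation that closes ring A (carbocycle) through C4a–C8a and then ring B (pyran) through O2–C3.
2. Enabling feature: on ring A the acetyl carbonyl carbon on C8a and the hydroxyl oxygen on C7 are cis and 1,3-related, so they can be held in one 2-methyl-2,3-dihydrofuran ring (a cyclic enol ether of the acetyl group). C8a is then the nucleophilic β-carbon of that enol ether, C4a is the β-carbon of a C6 ynone, and the tether dictates the C8a configuration.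
3. 23 ⇐ Weinreb amide 12 + dienediyne 21 (acetylide acylation). 21 comes from (S)-2-methylbutan-1-ol by Wittig, Takai and Negishi reactions.
4. 12 ⇐ (R)-pent-4-en-2-ol: RCM lactone, substrate-controlled syn-dihydroxylation (sets C7 and C8), lactone opening, oxidation and cyclodehydration to the dihydrofuran, then C1 by Vilsmeier formylation and reduction.
5. Ring order: temporary δ-lactone → temporary dihydrofuran → ring A → ring B (A and B in the key step).

Key step: step 13

Remark on the chemistry: the target is taken in the open 7-hydroxy/8a-acetyl form as drawn; a bridged hemiketal tautomer, if present at equilibrium, is treated as the same compound.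

**Step 1**
Reactants: 1 (R)-pent-4-en-2-ol; 2 methacryloyl chloride
Product: 3 (R)-pent-4-en-2-yl 2-methylprop-2-enoate
Conditions: Et3N, DMAP (cat.), CH2Cl2, 0 °C → rt
Reagents that add atoms: none
Why: DMAP-catalysed acylation of a secondary alcohol with an acid chloride, which leaves the carbinol stereocentre untouched.

**Step 2**
Reactants: 3 (R)-pent-4-en-2-yl 2-methylprop-2-enoate
Product: 4 (R)-3,6-dimethyl-5,6-dihydro-2H-pyran-2-one
Conditions: second-generation Grubbs catalyst (H2IMes)(PCy3)Cl2Ru=CHPh (3 mol %), toluene (0.01 M), 80 °C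
Reagents that add atoms: none
Why: Ring-closing metathesis of a methacrylate diene should give the six-membered α-methyl-α,β-unsaturated lactone with loss of ethylene, the ring enforcing the cis alkene geometry needed for the later diol.

**Step 3**
Reactants: 4 (R)-3,6-dimethyl-5,6-dihydro-2H-pyran-2-one
Product: 5 (3R,4R,6R)-3,4-dihydroxy-3,6-dimethyloxan-2-one
Conditions: K2OsO2(OH)4 (2 mol %), N-methylmorpholine N-oxide, acetone/H2O, 0 °C → rt
Reagents that add atoms: N-methylmorpholine N-oxide (C[N+]1([O-])CCOCC1); water (O)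
Why: Upjohn syn-dihydroxylation, in which osmylation of the half-chair lactone is expected on the face anti to the C6 methyl group, so the two cis hydroxyls (the later C7 and C8 oxygens) are set from the single purchased stereocentre.

**Step 4**
Reactants: 5 (3R,4R,6R)-3,4-dihydroxy-3,6-dimethyloxan-2-one
Product: 6 (3R,4R,6R)-4-[(tert-butyldimethylsilyl)oxy]-3-hydroxy-3,6-dimethyloxan-2-one
Conditions: TBSCl, imidazole, DMF, rt
Reagents that add atoms: tert-butyldimethylsilyl chloride (CC(C)(C)[Si](C)(C)Cl)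
Why: Silylation under these conditions should take the secondary hydroxyl and leave the hindered tertiary one free.

**Step 5**
Reactants: 6 (3R,4R,6R)-4-[(tert-butyldimethylsilyl)oxy]-3-hydroxy-3,6-dimethyloxan-2-one
Product: 7 (2R,3R,5R)-3-[(tert-butyldimethylsilyl)oxy]-2,5-dihydroxy-N-methoxy-N,2-dimethylhexanamide
Conditions: MeNH(OMe)·HCl, AlMe3, CH2Cl2, 0 °C → rt; aq. potassium sodium tartrate work-up
Reagents that add atoms: N,O-dimethylhydroxylamine hydrochloride (CNOC.Cl)
Why: Weinreb aminolysis of the lactone by the aluminium amide opens the ring to the Weinreb amide and frees the secondary alcohol that is oxidised next.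

**Step 6**
Reactants: 7 (2R,3R,5R)-3-[(tert-butyldimethylsilyl)oxy]-2,5-dihydroxy-N-methoxy-N,2-dimethylhexanamide
Product: 9 (2R,3R)-3-[(tert-butyldimethylsilyl)oxy]-N-methoxy-N,2,5-trimethyl-2,3-dihydrofuran-2-carboxamide, via keto alcohol 8 (not isolated)
Conditions: (n-Pr)4N[RuO4] (5 mol %), N-methylmorpholine N-oxide, 4 Å molecular sieves, CH2Cl2, rt; filter; then pyridinium p-toluenesulfonate (5 mol %), 4 Å molecular sieves, toluene, 50 °C
Reagents that add atoms: none
Why: Ley–Griffith oxidation gives the methyl ketone, whose tertiary γ-hydroxyl closes to the five-membered hemiketal, and acid-catalysed dehydration toward the ring CH2 should give the endocyclic enol ether, the purchased stereocentre being erased once it has done its work.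

**Step 7**
Reactants: 9 (2R,3R)-3-[(tert-butyldimethylsilyl)oxy]-N-methoxy-N,2,5-trimethyl-2,3-dihydrofuran-2-carboxamide
Product: 11 (2R,3R)-3-[(tert-butyldimethylsilyl)oxy]-4-formyl-N-methoxy-N,2,5-trimethyl-2,3-dihydrofuran-2-carboxamide, via iminium chloride 10 (not isolated)
Conditions: [Me2N=CHCl]Cl (1.5 equiv), DMF/CH2Cl2, 0 °C → rt; then aq. NaHCO3
Reagents that add atoms: (chloromethylene)dimethyliminium chloride (C[N+](C)=CCl.[Cl-]); water (O)
Why: Vilsmeier–Haack formylation of an enol ether at its β-carbon (the reaction that turns glycals into 2-C-formyl glycals) should install C1, the conjugated iminium salt being hydrolysed on work-up.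

**Step 8**
Reactants: 11 (2R,3R)-3-[(tert-butyldimethylsilyl)oxy]-4-formyl-N-methoxy-N,2,5-trimethyl-2,3-dihydrofuran-2-carboxamide
Product: 12 (2R,3R)-3-[(tert-butyldimethylsilyl)oxy]-4-(hydroxymethyl)-N-methoxy-N,2,5-trimethyl-2,3-dihydrofuran-2-carboxamide
Conditions: NaBH4, MeOH/THF, −20 °C; aq. NaHCO3; chromatography on Et3N-deactivated silica
Reagents that add atoms: none
Why: Borohydride 1,2-reduction of the vinylogous formate aldehyde should give the allylic alcohol while the Weinreb amide and silyl ether are inert at low temperature.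

**Step 9**
Reactants: 13 (S)-2-methylbutan-1-ol; 14 2-(triphenyl-λ5-phosphanylidene)propanal
Product: 16 (2E,4S)-2,4-dimethylhex-2-enal, via (S)-2-methylbutanal 15 (not isolated)
Conditions: TEMPO (10 mol %), PhI(OAc)2, CH2Cl2, 0 °C → rt; aq. NaHCO3 wash; then 14, toluene, 80 °C
Reagents that add atoms: none
Why: Oxoammonium (TEMPO) oxidation gives the α-chiral aldehyde under non-epimerising conditions and the Wittig reaction with the stabilised ylide should give the (E)-trisubstituted enal.

**Step 10**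
Reactants: 16 (2E,4S)-2,4-dimethylhex-2-enal
Product: 17 (1E,3E,5S)-1-iodo-3,5-dimethylhepta-1,3-diene
Conditions: CrCl2 (6 equiv), CHI3 (2 equiv), THF/dioxane, 0 °C → rt
Reagents that add atoms: iodoform (IC(I)I)
Why: Takai iodo-olefination should convert the aldehyde into the (E)-vinyl iodide with one-carbon extension.

**Step 11**
Reactants: 17 (1E,3E,5S)-1-iodo-3,5-dimethylhepta-1,3-diene; 18 1,4-bis(trimethylsilyl)buta-1,3-diyne
Product: 21 trimethyl[(5E,7E,9S)-7,9-dimethylundeca-5,7-dien-1,3-diyn-1-yl]silane, via lithium 4-(trimethylsilyl)buta-1,3-diynide 19 (not isolated), via chloro[4-(trimethylsilyl)buta-1,3-diynyl]zinc 20 (not isolated)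
Conditions: 18, MeLi·LiBr, THF, 0 °C → rt; ZnCl2, 0 °C; then 17, Pd(PPh3)4 (5 mol %), THF, rt
Reagents that add atoms: none
Why: Mono-desilylative lithiation of the bis-silyl diyne, transmetalation to zinc and Negishi coupling with the vinyl iodide should give the silyl-capped dienediyne with retention of alkene geometry.

**Step 12**
Reactants: 12 (2R,3R)-3-[(tert-butyldimethylsilyl)oxy]-4-(hydroxymethyl)-N-methoxy-N,2,5-trimethyl-2,3-dihydrofuran-2-carboxamide; 21 trimethyl[(5E,7E,9S)-7,9-dimethylundeca-5,7-dien-1,3-diyn-1-yl]silane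
Product: 23 (6E,8E,10S)-1-[(2R,3R)-3-[(tert-butyldimethylsilyl)oxy]-4-(hydroxymethyl)-2,5-dimethyl-2,3-dihydrofuran-2-yl]-8,10-dimethyldodeca-6,8-dien-2,4-diyn-1-one, via lithium dienediynide 22 (not isolated)
Conditions: 21, MeLi·LiBr, THF, −78 → 0 °C; separately 12, LiN(SiMe3)2 (1.0 equiv), THF, −78 °C; combine, −78 → −30 °C; aq. NH4Cl
Reagents that add atoms: none
Why: Silicon–lithium exchange gives the diynyl lithium, which should acylate the Weinreb amide only once because the chelated tetrahedral intermediate survives until work-up, the hydroxyl being masked as its lithium alkoxide.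

**Step 13**
Reactants: 23 (6E,8E,10S)-1-[(2R,3R)-3-[(tert-butyldimethylsilyl)oxy]-4-(hydroxymethyl)-2,5-dimethyl-2,3-dihydrofuran-2-yl]-8,10-dimethyldodeca-6,8-dien-2,4-diyn-1-one
Product: 25 (7R,8R,8aS)-8a-acetyl-8-[(tert-butyldimethylsilyl)oxy]-3-[(1E,3E,5S)-3,5-dimethylhepta-1,3-dien-1-yl]-7-hydroxy-7-methyl-7,8-dihydro-1H-isochromen-6(8aH)-one, via monocyclic enynone 24 (not isolated)
Conditions: [(2-biphenylyl)(t-Bu)2PAu(NCMe)]SbF6 (5 mol %), CH2Cl2, H2O (3 equiv), 0 °C → rt; aq. NH4Cl
Reagents that add atoms: water (O)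
Why: Proposed new method: the cationic monovalent gold complex activates the ynone triple bond and the β-carbon of the tetrasubstituted cyclic enol ether (C8a) attacks its distal carbon (C4a) anti to gold, which gives a bridged oxocarbenium ion at the acetyl carbon and a C5 vinyl–gold species; water adds to the oxocarbenium ion, the proton set free cleaves the C5–Au bond, and the bridged hemiketal opens to the acetyl group and the free C7 hydroxyl of 24, whose C1 hydroxyl then adds to the second gold-activated alkyne. The closest known reaction types are the gold-catalysed 6-endo-dig carbocyclization of cyclic silyl enol ethers onto tethered alkynes, which builds bridged bicycles with quaternary carbons, the hydroxycyclization of 1,6-enynes whose alkene is an enol ether, and the gold-catalysed hydroalkoxylation of alkynols; new here are the alkyl enol ether paired with an ynone acceptor and the two ring closures in one flask. Ring A closes 6-endo-dig through the C4a–C8a bond and ring B closes 6-endo-dig through the O2–C3 bond by anti-oxyauration and protodeauration. The only new stereocentre, the quaternary C8a, is controlled by the temporary dihydrofuran ring: the ynone arm on C7 can reach C8a only on its own face of that ring, so the acetyl carbon must end cis to the C7 oxygen on ring A, while C7 and C8 are already in place. The step needs C-attack at C4a instead of C5 and O-attack at C3 instead of C4: conjugation with the C6 carbonyl makes C4a the electrophilic alkyne carbon and 5-exo closure would give a more strained bicyclo[2.2.1] ion, C3 is the δ-carbon of the enynone and carries the cation-stabilising dienyl group, and the C8 oxygen is silylated so that it cannot add to the ynone.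

**Step 14**
Reactants: 25 (7R,8R,8aS)-8a-acetyl-8-[(tert-butyldimethylsilyl)oxy]-3-[(1E,3E,5S)-3,5-dimethylhepta-1,3-dien-1-yl]-7-hydroxy-7-methyl-7,8-dihydro-1H-isochromen-6(8aH)-one
Product: 26 (7R,8R,8aS)-8a-acetyl-8-[(tert-butyldimethylsilyl)oxy]-5-chloro-3-[(1E,3E,5S)-3,5-dimethylhepta-1,3-dien-1-yl]-7-hydroxy-7-methyl-7,8-dihydro-1H-isochromen-6(8aH)-one
Conditions: N-chlorosuccinimide (1.05 equiv), CH2Cl2, −20 → 0 °C, dark
Reagents that add atoms: N-chlorosuccinimide (O=C1CCC(=O)N1Cl)
Why: Electrophilic chlorination of the doubly vinylogous ester should occur at its α-carbon C5, the position that N-halosuccinimides attack in azaphilone chromophores containing the same O2–C3=C4–C4a=C5–C6=O unit.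

**Step 15**
Reactants: 26 (7R,8R,8aS)-8a-acetyl-8-[(tert-butyldimethylsilyl)oxy]-5-chloro-3-[(1E,3E,5S)-3,5-dimethylhepta-1,3-dien-1-yl]-7-hydroxy-7-methyl-7,8-dihydro-1H-isochromen-6(8aH)-one
Product: 27 (7R,8R,8aS)-8a-acetyl-5-chloro-3-[(1E,3E,5S)-3,5-dimethylhepta-1,3-dien-1-yl]-7,8-dihydroxy-7-methyl-7,8-dihydro-1H-isochromen-6(8aH)-one
Conditions: HF·pyridine, pyridine/THF, 0 °C → rt
Reagents that add atoms: none
Why: Fluoride cleavage of the secondary silyl ether under mildly acidic conditions should free the C8 hydroxyl without the retro-aldol cleavage that a basic fluoride source could trigger in this β-hydroxy ketone.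

**Compound list**
1 | (R)-pent-4-en-2-ol | C[C@@H](O)CC=C | starting material
2 | methacryloyl chloride | CC(=C)C(Cl)=O | starting material
3 | (R)-pent-4-en-2-yl 2-methylprop-2-enoate | C[C@@H](OC(=O)C(C)=C)CC=C | intermediate
4 | (R)-3,6-dimethyl-5,6-dihydro-2H-pyran-2-one | C[C@@H]1CC=C(C)C(=O)O1 | intermediate
5 | (3R,4R,6R)-3,4-dihydroxy-3,6-dimethyloxan-2-one | O=C1[C@](C)(O)[C@H](O)C[C@@H](C)O1 | intermediate
6 | (3R,4R,6R)-4-[(tert-butyldimethylsilyl)oxy]-3-hydroxy-3,6-dimethyloxan-2-one | O=C1[C@](C)(O)[C@H](O[Si](C)(C)C(C)(C)C)C[C@@H](C)O1 | intermediate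
7 | (2R,3R,5R)-3-[(tert-butyldimethylsilyl)oxy]-2,5-dihydroxy-N-methoxy-N,2-dimethylhexanamide | CON(C)C(=O)[C@](C)(O)[C@H](O[Si](C)(C)C(C)(C)C)C[C@@H](C)O | intermediate
8 | (2R,3R)-3-[(tert-butyldimethylsilyl)oxy]-2-hydroxy-N-methoxy-N,2-dimethyl-5-oxohexanamide (keto alcohol, in equilibrium with its cyclic hemiketal) | CON(C)C(=O)[C@](C)(O)[C@H](O[Si](C)(C)C(C)(C)C)CC(C)=O | intermediate
9 | (2R,3R)-3-[(tert-butyldimethylsilyl)oxy]-N-methoxy-N,2,5-trimethyl-2,3-dihydrofuran-2-carboxamide | CC1=C[C@@H](O[Si](C)(C)C(C)(C)C)[C@](C)(C(=O)N(C)OC)O1 | intermediate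
10 | N-{[(4R,5R)-4-[(tert-butyldimethylsilyl)oxy]-5-[methoxy(methyl)carbamoyl]-2,5-dimethyl-4,5-dihydrofuran-3-yl]methylidene}-N-methylmethanaminium chloride | CC1=C(C=[N+](C)C)[C@@H](O[Si](C)(C)C(C)(C)C)[C@](C)(C(=O)N(C)OC)O1.[Cl-] | intermediate
11 | (2R,3R)-3-[(tert-butyldimethylsilyl)oxy]-4-formyl-N-methoxy-N,2,5-trimethyl-2,3-dihydrofuran-2-carboxamide | CC1=C(C=O)[C@@H](O[Si](C)(C)C(C)(C)C)[C@](C)(C(=O)N(C)OC)O1 | intermediate
12 | (2R,3R)-3-[(tert-butyldimethylsilyl)oxy]-4-(hydroxymethyl)-N-methoxy-N,2,5-trimethyl-2,3-dihydrofuran-2-carboxamide | CC1=C(CO)[C@@H](O[Si](C)(C)C(C)(C)C)[C@](C)(C(=O)N(C)OC)O1 | intermediate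
13 | (S)-2-methylbutan-1-ol | CC[C@H](C)CO | starting material
14 | 2-(triphenyl-λ5-phosphanylidene)propanal | CC(C=O)=P(c1ccccc1)(c1ccccc1)c1ccccc1 | starting material
15 | (S)-2-methylbutanal | CC[C@H](C)C=O | intermediate
16 | (2E,4S)-2,4-dimethylhex-2-enal | CC[C@H](C)/C=C(C)/C=O | intermediate
17 | (1E,3E,5S)-1-iodo-3,5-dimethylhepta-1,3-diene | CC[C@H](C)/C=C(C)/C=C/I | intermediate
18 | 1,4-bis(trimethylsilyl)buta-1,3-diyne | C[Si](C)(C)C#CC#C[Si](C)(C)C | starting material
19 | lithium 4-(trimethylsilyl)buta-1,3-diyn-1-ide | [Li]C#CC#C[Si](C)(C)C | intermediate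
20 | chloro[4-(trimethylsilyl)buta-1,3-diyn-1-yl]zinc | Cl[Zn]C#CC#C[Si](C)(C)C | intermediate
21 | trimethyl[(5E,7E,9S)-7,9-dimethylundeca-5,7-dien-1,3-diyn-1-yl]silane | CC[C@H](C)/C=C(C)/C=C/C#CC#C[Si](C)(C)C | intermediate
22 | lithium (5E,7E,9S)-7,9-dimethylundeca-5,7-dien-1,3-diyn-1-ide | CC[C@H](C)/C=C(C)/C=C/C#CC#C[Li] | intermediate
23 | (6E,8E,10S)-1-[(2R,3R)-3-[(tert-butyldimethylsilyl)oxy]-4-(hydroxymethyl)-2,5-dimethyl-2,3-dihydrofuran-2-yl]-8,10-dimethyldodeca-6,8-dien-2,4-diyn-1-one | CC1=C(CO)[C@@H](O[Si](C)(C)C(C)(C)C)[C@](C)(C(=O)C#CC#C/C=C/C(C)=C/[C@@H](C)CC)O1 | intermediate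
24 | (4S,5R,6R)-4-acetyl-5-[(tert-butyldimethylsilyl)oxy]-3-[(3E,5E,7S)-5,7-dimethylnona-3,5-dien-1-yn-1-yl]-6-hydroxy-4-(hydroxymethyl)-6-methylcyclohex-2-en-1-one | CC[C@H](C)/C=C(C)/C=C/C#CC1=CC(=O)[C@](C)(O)[C@H](O[Si](C)(C)C(C)(C)C)[C@@]1(C(C)=O)CO | intermediate
25 | (7R,8R,8aS)-8a-acetyl-8-[(tert-butyldimethylsilyl)oxy]-3-[(1E,3E,5S)-3,5-dimethylhepta-1,3-dien-1-yl]-7-hydroxy-7-methyl-7,8-dihydro-1H-isochromen-6(8aH)-one | CC[C@H](C)/C=C(C)/C=C/C1=CC2=CC(=O)[C@](C)(O)[C@H](O[Si](C)(C)C(C)(C)C)[C@@]2(C(C)=O)CO1 | intermediate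
26 | (7R,8R,8aS)-8a-acetyl-8-[(tert-butyldimethylsilyl)oxy]-5-chloro-3-[(1E,3E,5S)-3,5-dimethylhepta-1,3-dien-1-yl]-7-hydroxy-7-methyl-7,8-dihydro-1H-isochromen-6(8aH)-one | CC[C@H](C)/C=C(C)/C=C/C1=CC2=C(Cl)C(=O)[C@](C)(O)[C@H](O[Si](C)(C)C(C)(C)C)[C@@]2(C(C)=O)CO1 | intermediate
27 | (7R,8R,8aS)-8a-acetyl-5-chloro-3-[(1E,3E,5S)-3,5-dimethylhepta-1,3-dien-1-yl]-7,8-dihydroxy-7-methyl-7,8-dihydro-1H-isochromen-6(8aH)-one | CC[C@H](C)/C=C(C)/C=C/C1=CC2=C(Cl)C(=O)[C@](C)(O)[C@H](O)[C@@]2(C(C)=O)CO1 | target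

**Step count**
Total steps: 15. Longest linear sequence: 12 steps (steps 1–8, then 12–15, from (R)-pent-4-en-2-ol); the side-chain branch is steps 9–11.

**Steps most likely to fail**

1. Step 13 (Proposed new method). The carbocyclization may be outrun by ionisation of the allylic C–O bonds of the enol ether, by hydration of an alkyne or by 5-exo closure, and the second alkyne may close 5-exo instead of 6-endo. The fallback makes the same C4a–C8a bond by an intramolecular Heck reaction, a known route to quaternary carbons on cyclic enol ethers. It sets out from 23: conjugate hydroiodination of the ynone (LiI, AcOH, MeCN, rt) should give the (2Z,6E,8E,10S)-1-[(2R,3R)-3-[(tert-butyldimethylsilyl)oxy]-4-(hydroxymethyl)-2,5-dimethyl-2,3-dihydrofuran-2-yl]-3-iodo-8,10-dimethyldodeca-2,6,8-trien-4-yn-1-one F1. Pd(OAc)2, PPh3 and Ag2CO3 in MeCN at 60 °C would then add the C4a–palladium bond across the enol ether (6-exo-trig, on the only face the tether allows), and β-hydride elimination toward the methyl group would give the bridged exocyclic enol ether (1S,5R,8R)-8-[(tert-butyldimethylsilyl)oxy]-2-[(3E,5E,7S)-5,7-dimethylnona-3,5-dien-1-yn-1-yl]-1-(hydroxymethyl)-5-methyl-7-methylidene-6-oxabicyclo[3.2.1]oct-2-en-4-one F2. Hydrolysis of F2 (pyridinium p-toluenesulfonate, wet THF) gives 24, which is isolated in this variant, and a silver-catalysed 6-endo hydroalkoxylation (AgOSO2CF3, CH2Cl2) returns to the route at 25.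

2. Step 14. Electrophilic chlorination may lack site selectivity (attack at C4 or on the dienyl chain, or over-chlorination). The fallback puts chlorine on C5 at the enolate stage of ring-B closure, where C5 is the only strongly nucleophilic carbon. It sets out from 23: silylation of the primary hydroxyl (Et3SiCl, imidazole, CH2Cl2) gives (6E,8E,10S)-1-[(2R,3R)-3-[(tert-butyldimethylsilyl)oxy]-2,5-dimethyl-4-{[(triethylsilyl)oxy]methyl}-2,3-dihydrofuran-2-yl]-8,10-dimethyldodeca-6,8-dien-2,4-diyn-1-one F3. The gold catalyst of step 13 in wet CH2Cl2 should then close only ring A, giving (4S,5R,6R)-4-acetyl-5-[(tert-butyldimethylsilyl)oxy]-3-[(3E,5E,7S)-5,7-dimethylnona-3,5-dien-1-yn-1-yl]-6-hydroxy-6-methyl-4-{[(triethylsilyl)oxy]methyl}cyclohex-2-en-1-one F4. Tris(dimethylamino)sulfonium difluorotrimethylsilicate in THF at −78 °C releases the C1 alkoxide, which adds to C3 (1,6-oxa-Michael, 6-endo-dig) to give a cross-conjugated dienolate; quenching with N-chlorosuccinimide at its α-carbon and warming with Et3N (allene-to-diene proton shift) should give 26, where the route is rejoined.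

3. Step 7. The chloroiminium salt and the HCl it releases may cause loss of the allylic silyloxy group or attack on the amide instead of C-formylation. The fallback introduces C1 by cross-coupling and sets out from 9: iodination of the enol ether β-carbon (N-iodosuccinimide, AgNO3 cat., MeCN, 60 °C, as used to make 2-iodoglycals) should give (2R,3S)-3-[(tert-butyldimethylsilyl)oxy]-4-iodo-N-methoxy-N,2,5-trimethyl-2,3-dihydrofuran-2-carboxamide F5. Stille coupling with Bu3SnCH2OH (Pd(PPh3)4, dioxane, 80 °C) then gives 12 directly, where the route is rejoined, bypassing 11 and step 8.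

**Further compounds**
F1 | step 13 | (2Z,6E,8E,10S)-1-[(2R,3R)-3-[(tert-butyldimethylsilyl)oxy]-4-(hydroxymethyl)-2,5-dimethyl-2,3-dihydrofuran-2-yl]-3-iodo-8,10-dimethyldodeca-2,6,8-trien-4-yn-1-one | CC1=C(CO)[C@@H](O[Si](C)(C)C(C)(C)C)[C@](C)(C(=O)/C=C(\I)C#C/C=C/C(C)=C/[C@@H](C)CC)O1
F2 | step 13 | (1S,5R,8R)-8-[(tert-butyldimethylsilyl)oxy]-2-[(3E,5E,7S)-5,7-dimethylnona-3,5-dien-1-yn-1-yl]-1-(hydroxymethyl)-5-methyl-7-methylidene-6-oxabicyclo[3.2.1]oct-2-en-4-one | C=C1O[C@@]2(C)C(=O)C=C(C#C/C=C/C(C)=C/[C@@H](C)CC)[C@]1(CO)[C@H]2O[Si](C)(C)C(C)(C)C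
F3 | step 14 | (6E,8E,10S)-1-[(2R,3R)-3-[(tert-butyldimethylsilyl)oxy]-2,5-dimethyl-4-{[(triethylsilyl)oxy]methyl}-2,3-dihydrofuran-2-yl]-8,10-dimethyldodeca-6,8-dien-2,4-diyn-1-one | CC1=C(CO[Si](CC)(CC)CC)[C@@H](O[Si](C)(C)C(C)(C)C)[C@](C)(C(=O)C#CC#C/C=C/C(C)=C/[C@@H](C)CC)O1
F4 | step 14 | (4S,5R,6R)-4-acetyl-5-[(tert-butyldimethylsilyl)oxy]-3-[(3E,5E,7S)-5,7-dimethylnona-3,5-dien-1-yn-1-yl]-6-hydroxy-6-methyl-4-{[(triethylsilyl)oxy]methyl}cyclohex-2-en-1-one | CC[C@H](C)/C=C(C)/C=C/C#CC1=CC(=O)[C@](C)(O)[C@H](O[Si](C)(C)C(C)(C)C)[C@@]1(C(C)=O)CO[Si](CC)(CC)CC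
F5 | step 7 | (2R,3S)-3-[(tert-butyldimethylsilyl)oxy]-4-iodo-N-methoxy-N,2,5-trimethyl-2,3-dihydrofuran-2-carboxamide | CC1=C(I)[C@@H](O[Si](C)(C)C(C)(C)C)[C@](C)(C(=O)N(C)OC)O1
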